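**Retrosynthetic overview**
1. The target comes from its bis(benzyl ether) by debenzylation. The tetrahydrofuran C2–O1 bond comes from acid-triggered closure of a benzylic tetraol, which is the LiAlH4 product of a γ-aryl-γ-butyrolactone (last ring).
2. The C4–CH2Ar bond comes from benzylation of the alkoxide–enolate dianion of that β-hydroxy lactone, anti to OLi and to the aryl group.
3. The lactone ring and the benzylic C2–O bond come from anodic benzylic C–H lactonisation of (S)-2-benzylmalic acid 1-methyl ester (key step, second ring).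
4. The quaternary carbinol C3 comes from enolate benzylation, with retention, of the pivalaldehyde dioxolanone of L-malic acid (temporary first ring). One benzyl bromide serves both C–C bond formations.
5. Ring order: dioxolanone (temporary), then γ-lactone (electrolysis), then tetrahydrofuran.

Assumption: 4-(benzyloxy)-3-methoxybenzyl bromide is bought as a catalogue compound, and atoms are called O1, C2 (aryl), C3 (carbinol), C4 (benzyl), C5 as in the target oxolane throughout.

**Route**

Step 1
Reactants: 1 L-malic acid; 2 pivalaldehyde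
Product: 3 2-[(2S,4S)-2-tert-butyl-5-oxo-1,3-dioxolan-4-yl]acetic acid (cis)
Conditions: 2 (2 equiv), TsOH·H2O (cat.), H2SO4 (cat.), pentane, reflux, Dean–Stark; recrystallise
Reagents that add atoms: pivalaldehyde, CC(C)(C)C=O
Why: Acid-catalysed acetalisation of the α-hydroxy acid unit (first stage of Seebach self-regeneration of stereocentres) gives mainly the cis five-membered acetal, whose new centre is set by the malic acid centre under equilibrating conditions and is purified by crystallisation.

Step 2
Reactants: 3 dioxolanone acid; 4 4-(benzyloxy)-3-methoxybenzyl bromide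
Product: 6 (3S)-4-[4-(benzyloxy)-3-methoxyphenyl]-3-hydroxy-3-(methoxycarbonyl)butanoic acid, via benzylated dioxolanone 5 (not isolated)
Conditions: LiN(SiMe3)2 (2.2 equiv), THF, −78 °C; 4 (1.1 equiv), −78 → −20 °C; then MeOH, K2CO3 (0.2 equiv), 0 °C → rt; 1 M HCl work-up
Reagents that add atoms: 4-(benzyloxy)-3-methoxybenzyl bromide, COc1cc(CBr)ccc1OCc1ccccc1; methanol, CO
Why: Enolate alkylation of the carboxylate–enolate dianion occurs anti to tert-butyl (self-regeneration of stereocentres, net retention at C3), and base-catalysed transesterification then opens the acylal carbonyl with loss of pivalaldehyde while the carboxylate stays untouched.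

Step 3
Reactants: 6 hydroxy half ester
Product: 7 methyl (2R,3R)-2-[4-(benzyloxy)-3-methoxyphenyl]-3-hydroxy-5-oxooxolane-3-carboxylate
Conditions: undivided cell, graphite felt anode, Pt cathode, 5 mA cm−2, 2.3 F mol−1, nBu4NPF6 (0.1 M), 2,6-lutidine (2 equiv), CH2Cl2/(CF3)2CHOH 9:1, rt
Reagents that add atoms: none
Why: Proposed new method: anodic dehydrogenative benzylic C(sp3)–H lactonisation of an aliphatic γ-aryl acid next to a fully substituted carbinol centre – the dialkoxyarene (about +1.3 V vs SCE) is the only group oxidised at carbon, 2,6-lutidine takes the benzylic proton of the radical cation, the benzyl radical loses a second electron, and the p-alkoxybenzyl cation is captured 5-exo by the tethered CO2H while protons are reduced to H2 at Pt; the acyloxy group raises the oxidation potential of 7 so oxidation stops after two electrons, C–C fragmentation is disfavoured because it would give an ester-destabilised cation, and closure through the rotamer that keeps the aryl group away from CO2Me sets C2 with aryl cis to OH; the closest known reaction types are anodic benzylic acyloxylation and the electrochemical lactonisation of 2-alkylbenzoic acids to phthalides.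

Step 4
Reactants: 7 hydroxy lactone ester; 4 4-(benzyloxy)-3-methoxybenzyl bromide
Product: 8 methyl (2R,3R,4R)-4-[4-(benzyloxy)-3-methoxybenzyl]-2-[4-(benzyloxy)-3-methoxyphenyl]-3-hydroxy-5-oxooxolane-3-carboxylate
Conditions: LiN(iPr)2 (2.3 equiv), THF/DMPU, −78 °C; 4 (1.2 equiv), −78 → −40 °C; 1 M HCl work-up
Reagents that add atoms: 4-(benzyloxy)-3-methoxybenzyl bromide, COc1cc(CBr)ccc1OCc1ccccc1
Why: Fráter–Seebach-type alkylation of the alkoxide–enolate dianion of a β-hydroxy lactone cannot β-eliminate (oxide is no leaving group), and the bromide enters the face opposite both the lithium alkoxide and the C2 aryl group, so the C4 benzyl ends trans to OH and aryl and cis to the ester.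

Step 5
Reactants: 8 benzylated lactone ester
Product: 10 (2R,3S,4S)-4-[4-(benzyloxy)-3-methoxybenzyl]-2-[4-(benzyloxy)-3-methoxyphenyl]-3-(hydroxymethyl)oxolan-3-ol, via tetraol 9 (not isolated)
Conditions: LiAlH4 (5 equiv), THF, 0 °C → rt; Na2SO4·10H2O quench, filter; crude 9, TsOH·H2O (5 mol %), CH2Cl2, 0 °C
Reagents that add atoms: none
Why: Hydride reduction turns lactone and ester into the tetraol, and acid-catalysed SN1 cycloetherification ionises only the p-alkoxybenzylic alcohol, whose cation is captured 5-exo by the C5 hydroxyl reversibly, so C2 settles with aryl trans to CH2OH and to the benzyl group while C3 and C4 are untouched.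

Step 6
Reactants: 10 bis(benzyl ether)
Product: 11 (2R,3S,4S)-4-(4-hydroxy-3-methoxybenzyl)-2-(4-hydroxy-3-methoxyphenyl)-3-(hydroxymethyl)oxolan-3-ol (target)
Conditions: H2 (1 atm), Pd/C (10 wt %), EtOAc/EtOH, rt, stopped at full O-debenzylation
Reagents that add atoms: none
Why: Catalytic hydrogenolysis cleaves the two aryl benzyl ethers much faster than the hindered cyclic benzylic C2–O1 bond next to the quaternary carbinol, and no stereocentre is touched.

**Compound list**
1 | L-malic acid, (S) | OC(=O)C[C@H](O)C(=O)O | starting material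
2 | pivalaldehyde | CC(C)(C)C=O | starting material
3 | 2-[(2S,4S)-2-tert-butyl-5-oxo-1,3-dioxolan-4-yl]acetic acid | OC(=O)C[C@@H]1O[C@H](C(C)(C)C)OC1=O | intermediate
4 | 4-(benzyloxy)-3-methoxybenzyl bromide | COc1cc(CBr)ccc1OCc1ccccc1 | starting material
5 | 2-[(2S,4S)-4-[4-(benzyloxy)-3-methoxybenzyl]-2-tert-butyl-5-oxo-1,3-dioxolan-4-yl]acetic acid | OC(=O)C[C@]1(Cc2ccc(OCc3ccccc3)c(OC)c2)O[C@H](C(C)(C)C)OC1=O | intermediate
6 | (3S)-4-[4-(benzyloxy)-3-methoxyphenyl]-3-hydroxy-3-(methoxycarbonyl)butanoic acid | OC(=O)C[C@@](O)(Cc1ccc(OCc2ccccc2)c(OC)c1)C(=O)OC | intermediate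
7 | methyl (2R,3R)-2-[4-(benzyloxy)-3-methoxyphenyl]-3-hydroxy-5-oxooxolane-3-carboxylate (aryl cis to OH) | C1C(=O)O[C@H](c2ccc(OCc3ccccc3)c(OC)c2)[C@@]1(O)C(=O)OC | intermediate
8 | methyl (2R,3R,4R)-4-[4-(benzyloxy)-3-methoxybenzyl]-2-[4-(benzyloxy)-3-methoxyphenyl]-3-hydroxy-5-oxooxolane-3-carboxylate | COc1cc(C[C@H]2C(=O)O[C@H](c3ccc(OCc4ccccc4)c(OC)c3)[C@@]2(O)C(=O)OC)ccc1OCc1ccccc1 | intermediate
9 | (2S,3S)-3-[4-(benzyloxy)-3-methoxybenzyl]-2-{(R)-[4-(benzyloxy)-3-methoxyphenyl](hydroxy)methyl}butane-1,2,4-triol | COc1cc(C[C@@H](CO)[C@](O)(CO)[C@H](O)c2ccc(OCc3ccccc3)c(OC)c2)ccc1OCc1ccccc1 | intermediate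
10 | (2R,3S,4S)-4-[4-(benzyloxy)-3-methoxybenzyl]-2-[4-(benzyloxy)-3-methoxyphenyl]-3-(hydroxymethyl)oxolan-3-ol | COc1cc(C[C@H]2CO[C@H](c3ccc(OCc4ccccc4)c(OC)c3)[C@@]2(O)CO)ccc1OCc1ccccc1 | intermediate
11 | (2R,3S,4S)-4-(4-hydroxy-3-methoxybenzyl)-2-(4-hydroxy-3-methoxyphenyl)-3-(hydroxymethyl)oxolan-3-ol | COc1cc(C[C@H]2CO[C@H](c3ccc(O)c(OC)c3)[C@@]2(O)CO)ccc1O | target

**Totals**
Total step count: 6. Longest linear sequence: 6 (from L-malic acid).

**Steps most likely to fail**

Risk 1 is step 3, the proposed new step.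
- The radical cation may lose a proton from the OCH2Ph group instead of C2.
- The carboxylate may be oxidised and decarboxylate.
- The C2 diastereoselectivity may be low.
- The fallback uses known chemistry. It sets out from 3 and comes back at 7, so steps 2 and 3 are not needed.
- The dianion of 3 (LiN(SiMe3)2, THF, −78 °C) adds to 4-(benzyloxy)-3-methoxybenzaldehyde anti to tert-butyl to give the aldol acid F1.
- Catalytic TsOH in CH2Cl2 closes it to the spirolactone F2. The aryl-bearing centre equilibrates there through the benzylic cation.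
- MeOH with catalytic TsOH then removes pivalaldehyde and gives 7.

Risk 2 is step 4.
- The geminal ester may erode the facial bias, or the dianion may be sluggish.
- The fallback sets out from 7 and comes back at 8.
- The same dianion is added to 4-(benzyloxy)-3-methoxybenzaldehyde. Only the aldolate whose new substituent lies cis to the ester can lactonise, and the other reverts by retro-aldol.
- Ring fusion therefore fixes C4 in the cis-fused dilactone F3.
- Et3SiH/CF3CO2H (ionic hydrogenolysis) cleaves the benzylic C–O bond of the new ring. Its cation is less destabilised than the one next to the carbinol carbon. This gives the lactone acid F4.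
- Me3SiCHN2 converts F4 into 8.

Risk 3 is step 6.
- Over-reduction can open the C2–O1 bond.
- The fallback sets out from 8 and comes back at 11, removing the benzyl groups before the sensitive ring exists.
- BCl3 with pentamethylbenzene (CH2Cl2, −78 °C) gives the bisphenol lactone F5.
- LiAlH4 gives the bisphenol tetraol F6.
- F6 closes without acid through its p-quinone methide on gentle warming in pH 7 buffer to give 11.

**Further compounds**
F1 | step 3 | 2-[(2S,4R)-4-{(R)-[4-(benzyloxy)-3-methoxyphenyl](hydroxy)methyl}-2-tert-butyl-5-oxo-1,3-dioxolan-4-yl]acetic acid | OC(=O)C[C@]1([C@H](O)c2ccc(OCc3ccccc3)c(OC)c2)O[C@H](C(C)(C)C)OC1=O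
F2 | step 3 | (2S,5R,6R)-6-[4-(benzyloxy)-3-methoxyphenyl]-2-tert-butyl-1,3,7-trioxaspiro[4.4]nonane-4,8-dione | C1C(=O)O[C@H](c2ccc(OCc3ccccc3)c(OC)c2)[C@@]1(O4)C(=O)O[C@H]4C(C)(C)C
F3 | step 4 | (1R,4S,5R,8R)-4,8-bis[4-(benzyloxy)-3-methoxyphenyl]-1-hydroxy-3,7-dioxabicyclo[3.3.0]octane-2,6-dione | O=C1O[C@H](c3ccc(OCc4ccccc4)c(OC)c3)[C@@]2(O)C(=O)O[C@H](c5ccc(OCc6ccccc6)c(OC)c5)[C@@H]12
F4 | step 4 | (2R,3R,4R)-4-[4-(benzyloxy)-3-methoxybenzyl]-2-[4-(benzyloxy)-3-methoxyphenyl]-3-hydroxy-5-oxooxolane-3-carboxylic acid | COc1cc(C[C@H]2C(=O)O[C@H](c3ccc(OCc4ccccc4)c(OC)c3)[C@@]2(O)C(=O)O)ccc1OCc1ccccc1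
F5 | step 6 | methyl (2R,3R,4R)-3-hydroxy-4-(4-hydroxy-3-methoxybenzyl)-2-(4-hydroxy-3-methoxyphenyl)-5-oxooxolane-3-carboxylate | COc1cc(C[C@H]2C(=O)O[C@H](c3ccc(O)c(OC)c3)[C@@]2(O)C(=O)OC)ccc1O
F6 | step 6 | (2S,3S)-3-(4-hydroxy-3-methoxybenzyl)-2-[(R)-hydroxy(4-hydroxy-3-methoxyphenyl)methyl]butane-1,2,4-triol | COc1cc(C[C@@H](CO)[C@](O)(CO)[C@H](O)c2ccc(O)c(OC)c2)ccc1O
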